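**Retrosynthetic overview**
1. Target ⇐ hydrolysis of four catechol acetonides ⇐ selective cleavage of two methyl esters of the fully protected 1‑aryl‑1,2‑dihydronaphthalene.
2. Carbocycle ⇐ one‑flask radical [4+2] annulation: C1–C2 by Giese addition of an o‑formyl diarylmethyl radical (released from a lactol by photoredox/PPh3 deoxygenation) to a fumarate already carrying both (R)‑aryl‑lactate esters; C3–C4 by aldol closure of the resulting enolate; then dehydration.
3. Lactol ⇐ two molecules of one protected aldehyde; directed ortho‑lithiation puts C1 on the ring carbon next to oxygen, which fixes the 7,8‑dioxygenation pattern.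
4. Fumarate ⇐ fumaryl chloride + 2 × protected (R)‑aryl‑lactate ⇐ aryl Grignard + methyl (R)‑glycidate; all four arenes ⇐ catechol.
5. Ring order: four dioxole (acetonide) rings, then a transient lactol ring, then the carbocycle (the only ring built on the skeleton).

**Route**

Step 1
Reactants: 1 catechol
Product: 2 2,2-dimethyl-1,3-benzodioxole
Conditions: 2,2-dimethoxypropane, p-TsOH (cat.), PhMe, reflux (4 Å MS Soxhlet)
Reagents that add atoms: 2,2-dimethoxypropane, COC(C)(C)OC
Why: Acid-catalysed transketalisation (acetonide formation) of the 1,2-diol, driven by removal of methanol; no stereocentre.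

Step 2
Reactants: 2 2,2-dimethyl-1,3-benzodioxole
Product: 3 5-bromo-2,2-dimethyl-1,3-benzodioxole
Conditions: NBS, MeCN, 0 °C → rt
Reagents that add atoms: N-bromosuccinimide, O=C1CCC(=O)N1Br
Why: Electrophilic aromatic bromination para to a ring oxygen; C5 and C6 are equivalent, so one monobromide forms.

Step 3
Reactants: 3 5-bromo-2,2-dimethyl-1,3-benzodioxole
Product: 5 2,2-dimethyl-1,3-benzodioxole-5-carbaldehyde, via (2,2-dimethyl-1,3-benzodioxol-5-yl)lithium 4 (not isolated)
Conditions: n-BuLi, THF, −78 °C; DMF, −78 → 0 °C; 1 M HCl, 0 °C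
Reagents that add atoms: N,N-dimethylformamide, CN(C)C=O
Why: Bromine–lithium exchange and formylation of the aryllithium with DMF (Bouveault-type aldehyde synthesis); the acetonide is inert to the organolithium at −78 °C and to the brief cold acid quench.

Step 4
Reactants: 5 2,2-dimethyl-1,3-benzodioxole-5-carbaldehyde (two molecules: one is lithiated, one is the electrophile)
Product: 8 3-(2,2-dimethyl-1,3-benzodioxol-5-yl)-4,5-(isopropylidenedioxy)-1,3-dihydroisobenzofuran-1-ol (lactol, mixture of diastereomers), via lithium [2-(dimethylamino)ethyl](methyl)amino(2,2-dimethyl-1,3-benzodioxol-5-yl)methanolate 6 (not isolated), via its 4-lithio derivative 7 (not isolated)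
Conditions: LiN(Me)CH2CH2NMe2 (from the diamine + n-BuLi), THF, −20 °C; n-BuLi, −20 °C; then second portion of 5, −78 → 0 °C; aq. HCl (pH 5)
Reagents that add atoms: none
Why: α-Amino-alkoxide-directed ortho-lithiation (Comins protocol): the in situ hemiaminalate and the adjacent ring oxygen direct deprotonation to C4, the aryllithium adds to a second molecule of 5, and hydrolysis gives the hydroxy aldehyde, which closes to the lactol; both new stereocentres are uncontrolled and are erased in step 7.

Step 5
Reactants: 3 5-bromo-2,2-dimethyl-1,3-benzodioxole; 9 methyl (R)-glycidate [methyl (2R)-oxirane-2-carboxylate]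
Product: 11 methyl (2R)-3-(2,2-dimethyl-1,3-benzodioxol-5-yl)-2-hydroxypropanoate, via (2,2-dimethyl-1,3-benzodioxol-5-yl)magnesium bromide 10 (not isolated)
Conditions: Mg, THF, reflux; CuI (10 mol %), −40 °C; 9, −40 → −20 °C; 1 M HCl, 0 °C
Reagents that add atoms: none
Why: Copper-catalysed Grignard opening of the epoxide at the unsubstituted C3 (SN2); C2 is untouched, so the (R) centre of 9 becomes the (R) centre of the 2-hydroxy ester.

Step 6
Reactants: 11 methyl (2R)-3-(2,2-dimethyl-1,3-benzodioxol-5-yl)-2-hydroxypropanoate (2.1 equiv); 12 fumaryl chloride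
Product: 13 bis[(2R)-3-(2,2-dimethyl-1,3-benzodioxol-5-yl)-1-methoxy-1-oxopropan-2-yl] (2E)-but-2-enedioate
Conditions: pyridine, DMAP (cat.), CH2Cl2, 0 °C → rt
Reagents that add atoms: none
Why: Double O-acylation of the secondary alcohol by the bis-acid chloride (pyridine/DMAP esterification); no bond to a stereocentre is broken and the E-alkene is retained.

Step 7
Reactants: 8 lactol (1.5 equiv); 13 fumarate bis-ester
Product: 16 bis[(2R)-3-(2,2-dimethyl-1,3-benzodioxol-5-yl)-1-methoxy-1-oxopropan-2-yl] (1R,2S)-1-(2,2-dimethyl-1,3-benzodioxol-5-yl)-7,8-(isopropylidenedioxy)-1,2-dihydronaphthalene-2,3-dicarboxylate (1,2-trans), via the 4-hydroxy-1,2,3,4-tetrahydronaphthalene diester 14 (not isolated), via its 4-methanesulfonate 15 (not isolated)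
Conditions: [Ir(dFMeppy)2(dtbbpy)]PF6 (2 mol %), PPh3 (1.5 equiv), 2,4,6-collidine, PhMe/MeCN, 450 nm LEDs, rt, Ar; then MsCl, Et3N, CH2Cl2, 0 °C; DBU (0.3 equiv), rt; chromatographic separation of the two C1 diastereomers
Reagents that add atoms: none
Why: Proposed new method: photo-oxidised PPh3 captures the lactol OH (or the benzhydrol OH of the open tautomer), and β-scission of the phosphoranyl radical expels Ph3P=O to give the α-oxy benzylic radical, which ring-opens by C–O β-scission to the o-formyl diarylmethyl radical (aryl aldehyde plus doubly benzylic radical, exergonic); this radical adds to the fumarate (Giese addition, forms C1–C2), Ir(II) reduces the α-ester radical to the enolate (radical–polar crossover), and the enolate closes C3–C4 by intramolecular aldol addition to the unveiled aldehyde; MsCl/Et3N then eliminates the benzylic β-hydroxy ester to the C3=C4 enoate and DBU equilibrates C2 to the thermodynamic trans isomer; C1 is created in the radical addition with no reliable facial bias, so both trans diastereomers form and the (1R,2S) one is isolated, the (R)-ester centres making them separable; closest known reaction types are photoredox/phosphine deoxygenative generation of benzylic radicals from alcohols, Giese addition with radical–polar-crossover aldol termination, and the photoenolisation/[4+2] annulation of 2-benzylbenzaldehydes, whose product type it reproduces.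

Step 8
Reactants: 16 protected (1R,2S)-dihydronaphthalene tetraester
Product: 17 (1R,2S)-2,3-bis{[(1R)-1-carboxy-2-(2,2-dimethyl-1,3-benzodioxol-5-yl)ethoxy]carbonyl} compound (both methyl esters cleaved, acetonides intact)
Conditions: Me3SnOH (6 equiv), 1,2-dichloroethane, 70 °C; 0.1 M HCl work-up
Reagents that add atoms: trimethyltin hydroxide, C[Sn](C)(C)O
Why: Trimethyltin hydroxide cleaves the unhindered methyl esters selectively over the two hindered secondary lactate-type esters under near-neutral conditions, so the α-acyloxy centres are kept and C2 stays trans (its thermodynamic configuration).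

Step 9
Reactants: 17 tetra-acetonide diacid
Product: 18 target, (1R,2S)-1-(3,4-dihydroxyphenyl)-7,8-dihydroxy-1,2-dihydronaphthalene-2,3-dicarboxylic acid 2,3-bis[(1R)-1-carboxy-2-(3,4-dihydroxyphenyl)ethyl] ester
Conditions: TFA/H2O 9:1, 0 °C → rt, Ar; reversed-phase HPLC
Reagents that add atoms: none
Why: Acid-catalysed ketal hydrolysis of the four catechol acetonides; the ester bonds and the trans-1,2-dihydronaphthalene are stable to TFA and no stereocentre is touched.

**Compound list**
1 | catechol | Oc1ccccc1O | starting material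
2 | 2,2-dimethyl-1,3-benzodioxole | CC1(C)Oc2ccccc2O1 | intermediate
3 | 5-bromo-2,2-dimethyl-1,3-benzodioxole | CC1(C)Oc2ccc(Br)cc2O1 | intermediate
4 | (2,2-dimethyl-1,3-benzodioxol-5-yl)lithium | CC1(C)Oc2ccc([Li])cc2O1 | intermediate
5 | 2,2-dimethyl-1,3-benzodioxole-5-carbaldehyde | CC1(C)Oc2ccc(C=O)cc2O1 | intermediate
6 | lithium [2-(dimethylamino)ethyl](methyl)amino(2,2-dimethyl-1,3-benzodioxol-5-yl)methanolate | CN(C)CCN(C)C([O-])c1ccc2OC(C)(C)Oc2c1.[Li+] | intermediate
7 | 4-lithio derivative of 6 (C–Li between the ring oxygen and the hemiaminalate carbon) | CN(C)CCN(C)C([O-])c1ccc2OC(C)(C)Oc2c1[Li].[Li+] | intermediate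
8 | 3-(2,2-dimethyl-1,3-benzodioxol-5-yl)-4,5-(isopropylidenedioxy)-1,3-dihydroisobenzofuran-1-ol (diastereomer mixture) | OC1OC(c2ccc3OC(C)(C)Oc3c2)c2c1ccc1OC(C)(C)Oc21 | intermediate
9 | methyl (R)-glycidate | COC(=O)[C@H]1CO1 | starting material
10 | (2,2-dimethyl-1,3-benzodioxol-5-yl)magnesium bromide | CC1(C)Oc2ccc([Mg]Br)cc2O1 | intermediate
11 | methyl (2R)-3-(2,2-dimethyl-1,3-benzodioxol-5-yl)-2-hydroxypropanoate | COC(=O)[C@H](O)Cc1ccc2OC(C)(C)Oc2c1 | intermediate
12 | fumaryl chloride | ClC(=O)/C=C/C(=O)Cl | starting material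
13 | bis[(2R)-3-(2,2-dimethyl-1,3-benzodioxol-5-yl)-1-methoxy-1-oxopropan-2-yl] fumarate | COC(=O)[C@@H](Cc1ccc2OC(C)(C)Oc2c1)OC(=O)/C=C/C(=O)O[C@H](Cc1ccc2OC(C)(C)Oc2c1)C(=O)OC | intermediate
14 | bis[(2R)-3-(2,2-dimethyl-1,3-benzodioxol-5-yl)-1-methoxy-1-oxopropan-2-yl] 1-(2,2-dimethyl-1,3-benzodioxol-5-yl)-4-hydroxy-7,8-(isopropylidenedioxy)-1,2,3,4-tetrahydronaphthalene-2,3-dicarboxylate (ring stereocentres as a mixture) | COC(=O)[C@@H](Cc1ccc2OC(C)(C)Oc2c1)OC(=O)C1C(O)c2ccc3OC(C)(C)Oc3c2C(c2ccc3OC(C)(C)Oc3c2)C1C(=O)O[C@H](Cc1ccc2OC(C)(C)Oc2c1)C(=O)OC | intermediate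
15 | 4-methanesulfonate of 14 | COC(=O)[C@@H](Cc1ccc2OC(C)(C)Oc2c1)OC(=O)C1C(OS(C)(=O)=O)c2ccc3OC(C)(C)Oc3c2C(c2ccc3OC(C)(C)Oc3c2)C1C(=O)O[C@H](Cc1ccc2OC(C)(C)Oc2c1)C(=O)OC | intermediate
16 | protected (1R,2S)-1-aryl-1,2-dihydronaphthalene-2,3-dicarboxylate bis[(R)-aryl-lactate methyl ester] (four acetonides) | O=C(O[C@H](Cc1ccc2OC(C)(C)Oc2c1)C(=O)OC)C1=Cc2ccc3OC(C)(C)Oc3c2[C@@H](c2ccc3OC(C)(C)Oc3c2)[C@@H]1C(=O)O[C@H](Cc1ccc2OC(C)(C)Oc2c1)C(=O)OC | intermediate
17 | tetra-acetonide diacid (methyl esters of 16 cleaved) | O=C(O[C@H](Cc1ccc2OC(C)(C)Oc2c1)C(=O)O)C1=Cc2ccc3OC(C)(C)Oc3c2[C@@H](c2ccc3OC(C)(C)Oc3c2)[C@@H]1C(=O)O[C@H](Cc1ccc2OC(C)(C)Oc2c1)C(=O)O | intermediate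
18 | CNP0244800.2 | O=C(O[C@H](Cc1ccc(O)c(O)c1)C(=O)O)C1=Cc2ccc(O)c(O)c2[C@@H](c2ccc(O)c(O)c2)[C@@H]1C(=O)O[C@H](Cc1ccc(O)c(O)c1)C(=O)O | target

**Step count**
Total: 9 steps. Longest linear sequence: 7 steps (steps 1, 2, 3, 4, 7, 8, 9; the branch through steps 1, 2, 5, 6, 7, 8, 9 is equally long).

**Steps most likely to fail, with fallbacks**

Step 7 is the main risk. The first-formed cyclic α-oxy radical may add to the fumarate before it ring-opens, and the stabilised diarylmethyl radical adds slowly and reversibly, so dimerisation competes. C1 is formed without control, so at best about half of the material is the wanted diastereomer. The DBU equilibration must also not touch the ester α-centres. The fallback sets out from 8 and 13 and replaces the radical addition by a cycloaddition. Lactol 8 is dehydrated with catalytic camphorsulfonic acid over molecular sieves in the presence of 13 to the isobenzofuran F1. F1 is trapped in situ by 13 in a Diels–Alder reaction, run with MgBr2·OEt2 at low temperature so that the chelated lactate-type esters can bias the approach, to give the oxa-bridged cycloadduct F2. Et3SiH/BF3·OEt2 at −78 → −20 °C then opens the bridge at the diaryl-substituted carbon and delivers hydride to C1. This gives 14, where the fallback comes back to the route; mesylation, elimination and equilibration then follow as in step 7.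

Step 4 is the second risk. The ortho-lithiation may be incomplete or go to the other ortho position, and excess n-BuLi consumes part of the aldehyde used as electrophile. The fallback sets out from 3 and 5. Bromide 3 is deprotonated with LDA at −78 °C at C4, the position flanked by bromine and the ring oxygen, and the aryllithium is added to 5 to give the bromo carbinol F3. Treatment of F3 with n-BuLi (2.2 equiv; O–H deprotonation, then Br/Li exchange) and DMF, followed by acidic work-up, gives the hydroxy aldehyde, which closes to 8, where the fallback comes back to the route.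

Step 8 is the third risk. The two internal α-acyloxy esters may be cleaved alongside the methyl esters. The fallback sets out from 16 and makes no new isolable compound (F0). AlBr3/tetrahydrothiophene in CH2Cl2 at 0 °C → rt removes the methyl esters by SN2 demethylation and opens the four acetonides in the same operation, with no thiol present that could add to the enoate. Aqueous work-up then gives 18 directly, where the fallback comes back to the route, bypassing 17 and step 9.

**Further compounds**
F1 | step 7 | 1-(2,2-dimethyl-1,3-benzodioxol-5-yl)-6,7-(isopropylidenedioxy)isobenzofuran | C1=C2C=CC3=C(OC(C)(C)O3)C2=C(O1)c1ccc2OC(C)(C)Oc2c1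
F2 | step 7 | bis[(2R)-3-(2,2-dimethyl-1,3-benzodioxol-5-yl)-1-methoxy-1-oxopropan-2-yl] 1-(2,2-dimethyl-1,3-benzodioxol-5-yl)-7,8-(isopropylidenedioxy)-1,4-epoxy-1,2,3,4-tetrahydronaphthalene-2,3-dicarboxylate (2,3-trans) | COC(=O)[C@@H](Cc1ccc2OC(C)(C)Oc2c1)OC(=O)C1C2OC(c3ccc4OC(C)(C)Oc4c3)(C1C(=O)O[C@H](Cc5ccc6OC(C)(C)Oc6c5)C(=O)OC)c1c2ccc2OC(C)(C)Oc12
F3 | step 4 | (5-bromo-2,2-dimethyl-1,3-benzodioxol-4-yl)(2,2-dimethyl-1,3-benzodioxol-5-yl)methanol | OC(c1ccc2OC(C)(C)Oc2c1)c1c(Br)ccc2OC(C)(C)Oc12
F0 | step 8 | none | none
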